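**Plan**
- Enabling feature: in the carbocycle (C4a, C5, C6, C7, C8, C8a) the C8 ketone sits next to the C7 tertiary carbinol. This α‑ketol joins two carbonyl‑derived carbons, so the first cut is C7–C8 (retro‑benzoin, polarity reversal at C8), leaving a monocyclic 2H‑pyran‑3‑carbaldehyde with a 1,4‑diketone arm.
- Second cut: C4a–C5 (sp2–sp3), giving a 4‑triflyloxy‑2H‑pyran‑3‑carbaldehyde and a β‑branched alkylzinc. The pyran is traced to a 4‑pyranone made from an enaminone and crotonyl chloride; the arm is traced to (S)‑γ‑undecalactone.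
- Forward order: the pyran ring is made first (step 4), the arm is joined by Negishi coupling (step 8), and the carbocycle is closed last by an intramolecular crossed benzoin (step 10).
- Stereochemistry: C6 comes from trans‑selective α‑hydroxymethylation of the lactone enolate. The lactone ring and its carbinol are temporary control elements; the ring is opened and the carbinol is oxidised to the side‑chain ketone. C7 is set in the benzoin under control of C6.

Key step: step 10

Remark: (S)‑γ‑undecalactone (1) is taken as a purchasable single enantiomer; isochromene numbering (C1, O2, C3, C4, C4a, C5–C8, C8a) is used for the target.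

**Step 1**
Reactants: 1 (S)‑γ‑undecalactone [(5S)‑5‑heptyloxolan‑2‑one]
Product: 3 (3R,5S)‑5‑heptyl‑3‑(hydroxymethyl)oxolan‑2‑one, via lithium enolate 2 (not isolated)
Conditions: LiN(i‑Pr)2, THF, −78 °C; CH2O (gas, from cracked paraformaldehyde), −78 to −40 °C
Reagents that add atoms: formaldehyde C=O
Why: Lactone enolate aldol (α‑hydroxymethylation) in which the electrophile should enter anti to the C5 heptyl group, giving the trans product and fixing the carbon that becomes C6.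

**Step 2**
Reactants: 3 (3R,5S)‑5‑heptyl‑3‑(hydroxymethyl)oxolan‑2‑one
Product: 5 [(3R,5S)‑5‑heptyl‑2‑methoxy‑2‑methyloxolan‑3‑yl]methanol (anomer mixture), via keto diol 4 (not isolated)
Conditions: MeLi (2.2 equiv), THF, −78 °C; then MeOH, pyridinium p‑toluenesulfonate (cat.), 3 Å molecular sieves, rt
Reagents that add atoms: methyllithium [Li]C; methanol CO
Why: Mono‑addition of MeLi to a γ‑lactone stops at the lithium lactolate, and acid‑catalysed ketalisation in methanol then locks the γ‑hydroxy methyl ketone as a cyclic mixed ketal, so the α‑centre is not next to a free ketone during iodination and metalation.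

**Step 3**
Reactants: 5 [(3R,5S)‑5‑heptyl‑2‑methoxy‑2‑methyloxolan‑3‑yl]methanol
Product: 6 (3S,5S)‑5‑heptyl‑3‑(iodomethyl)‑2‑methoxy‑2‑methyloxolane
Conditions: I2, PPh3, imidazole, CH2Cl2, 0 °C to rt
Reagents that add atoms: iodine II
Why: Appel iodination of the primary alcohol under imidazole buffering, which should leave the acid‑labile ketal and both stereocentres untouched.

**Step 4**
Reactants: 7 ethyl 2‑[(dimethylamino)methylidene]‑3‑oxobutanoate; 8 (E)‑but‑2‑enoyl chloride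
Product: 10 ethyl 4‑oxo‑6‑[(E)‑prop‑1‑enyl]‑4H‑pyran‑3‑carboxylate, via diketo enaminone 9 (not isolated)
Conditions: LiN(SiMe3)2 (2.5 equiv), THF, −78 °C; then 2 M HCl, rt
Reagents that add atoms: none
Why: Claisen‑type C‑acylation of the methyl ketone enolate, then acid‑promoted addition–elimination of the enol oxygen at the enaminone carbon with loss of dimethylamine, a standard 4‑pyranone‑3‑carboxylate synthesis that forms the pyran ring.

**Step 5**
Reactants: 10 ethyl 4‑oxo‑6‑[(E)‑prop‑1‑enyl]‑4H‑pyran‑3‑carboxylate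
Product: 12 ethyl 6‑[(E)‑prop‑1‑enyl]‑4‑(trifluoromethylsulfonyloxy)‑2H‑pyran‑3‑carboxylate, via lithium enolate 11 (not isolated)
Conditions: LiBH(s‑Bu)3, THF, −78 °C; then N‑(5‑chloropyridin‑2‑yl)bis(trifluoromethanesulfonyl)imide, −78 to 0 °C
Reagents that add atoms: N‑(5‑chloropyridin‑2‑yl)bis(trifluoromethanesulfonyl)imide FC(F)(F)S(=O)(=O)N(c1ccc(Cl)cn1)S(=O)(=O)C(F)(F)F
Why: Conjugate hydride addition at the unsubstituted, doubly activated C2 of the pyranone gives the β‑keto ester enolate, which is trapped on oxygen as the enol triflate (reductive enolate triflation, as practised on chromone‑3‑carboxylates).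

**Step 6**
Reactants: 12 ethyl 6‑[(E)‑prop‑1‑enyl]‑4‑(trifluoromethylsulfonyloxy)‑2H‑pyran‑3‑carboxylate
Product: 13 3‑(hydroxymethyl)‑6‑[(E)‑prop‑1‑enyl]‑2H‑pyran‑4‑yl trifluoromethanesulfonate
Conditions: i‑Bu2AlH (2.2 equiv), CH2Cl2, −78 °C; crude product used at once
Reagents that add atoms: none
Why: 1,2‑Reduction of a β‑triflyloxy enoate to the allylic alcohol by i‑Bu2AlH at low temperature, where the enol triflate should survive and electrocyclic opening of the 2H‑pyran is frozen.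

**Step 7**
Reactants: 13 3‑(hydroxymethyl)‑6‑[(E)‑prop‑1‑enyl]‑2H‑pyran‑4‑yl trifluoromethanesulfonate
Product: 14 3‑formyl‑6‑[(E)‑prop‑1‑enyl]‑2H‑pyran‑4‑yl trifluoromethanesulfonate
Conditions: MnO2 (excess), CH2Cl2, 0 °C to rt
Reagents that add atoms: none
Why: Chemoselective allylic oxidation that restores the donor–acceptor conjugation (ring oxygen to formyl group) expected to stabilise the 2H‑pyran.

**Step 8**
Reactants: 6 (3S,5S)‑5‑heptyl‑3‑(iodomethyl)‑2‑methoxy‑2‑methyloxolane; 14 3‑formyl‑6‑[(E)‑prop‑1‑enyl]‑2H‑pyran‑4‑yl trifluoromethanesulfonate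
Product: 17 4‑[(2S,4S)‑2‑acetyl‑4‑hydroxyundecyl]‑6‑[(E)‑prop‑1‑enyl]‑2H‑pyran‑3‑carbaldehyde, via alkylzinc iodide 15 (not isolated), via coupled ketal aldehyde 16 (not isolated)
Conditions: 6, Zn dust (1,2‑dibromoethane‑activated), LiCl, THF, 40 °C; then 14, Pd(OAc)2 (3 mol %), 2‑dicyclohexylphosphino‑2',6'‑dimethoxybiphenyl (6 mol %), THF, rt; then pyridinium p‑toluenesulfonate, acetone/H2O, rt
Reagents that add atoms: water O
Why: Zinc insertion gives a γ‑ketal alkylzinc iodide (a protected zinc homoenolate, a stable reagent class), Negishi sp3–sp2 coupling with the vinylogous acyl triflate forms C4a–C5 without touching the β‑stereocentre or the aldehyde, and mild acid unmasks the γ‑hydroxy methyl ketone.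

**Step 9**
Reactants: 17 4‑[(2S,4S)‑2‑acetyl‑4‑hydroxyundecyl]‑6‑[(E)‑prop‑1‑enyl]‑2H‑pyran‑3‑carbaldehyde
Product: 18 4‑[(2S)‑2‑acetyl‑4‑oxoundecyl]‑6‑[(E)‑prop‑1‑enyl]‑2H‑pyran‑3‑carbaldehyde
Conditions: 1,1,1‑triacetoxy‑1,1‑dihydro‑1,2‑benziodoxol‑3(1H)‑one, CH2Cl2, 0 °C to rt
Reagents that add atoms: none
Why: Periodinane oxidation of the secondary carbinol (the temporary stereocentre) to the side‑chain ketone under near‑neutral conditions that should not epimerise the α‑acetyl centre or touch the aldehyde.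

**Step 10**
Reactants: 18 4‑[(2S)‑2‑acetyl‑4‑oxoundecyl]‑6‑[(E)‑prop‑1‑enyl]‑2H‑pyran‑3‑carbaldehyde
Product: 19 (6S,7S)‑7‑hydroxy‑7‑methyl‑6‑(2‑oxononyl)‑3‑[(E)‑prop‑1‑enyl]‑6,7‑dihydro‑1H‑isochromen‑8(5H)‑one
Conditions: 2‑(pentafluorophenyl)‑6,7‑dihydro‑5H‑pyrrolo[2,1‑c][1,2,4]triazol‑2‑ium tetrafluoroborate (20 mol %), Et3N (1 equiv), toluene (0.02 M), rt
Reagents that add atoms: none
Why: The triazolylidene adds to the formyl group and proton transfer gives the enaminol (acyl‑anion equivalent), whose C8 attacks the acetyl carbonyl C7; collapse of the adduct releases the carbene and leaves the C8 ketone beside the new C7 carbinol. The closest known reaction is the carbene‑catalysed intramolecular crossed aldehyde–ketone benzoin of 2‑(3‑oxobutyl)aryl aldehydes to 2‑hydroxy‑2‑methyl‑1‑tetralones, with the donor–acceptor pyran here in the place of the arene. The carbocycle closes in 6‑exo‑trig mode through the C7–C8 bond. C7 is set by C6: in a chair‑like transition state the 2‑oxononyl arm is pseudo‑equatorial, the ketone oxygen is pseudo‑equatorial and syn to the enaminol O–H that transfers its proton, and the methyl group is pseudo‑axial away from the azolium, which puts the C7 hydroxyl trans to the C6 arm (7S). The addition is reversible and this isomer also keeps the in‑plane O–H···O=C8 hydrogen bond, so kinetic and thermodynamic preferences should agree. The step needs acyl‑anion rather than homoenolate reactivity (the fully substituted C4a blocks the latter), attack on the acetyl rather than the heptyl ketone (six‑ versus seven‑membered ring) and no epimerisation at C6 (only a weak amine base is present).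

**Compound list**
1 | (S)‑γ‑undecalactone, (5S)‑5‑heptyloxolan‑2‑one | O=C1CC[C@H](CCCCCCC)O1 | starting material
2 | lithium enolate of 1 | [Li+].[O-]C1=CC[C@H](CCCCCCC)O1 | intermediate
3 | (3R,5S)‑5‑heptyl‑3‑(hydroxymethyl)oxolan‑2‑one | O=C1[C@@H](CO)C[C@H](CCCCCCC)O1 | intermediate
4 | (3R,5S)‑5‑hydroxy‑3‑(hydroxymethyl)dodecan‑2‑one | CC(=O)[C@@H](CO)C[C@@H](O)CCCCCCC | intermediate
5 | [(3R,5S)‑5‑heptyl‑2‑methoxy‑2‑methyloxolan‑3‑yl]methanol (anomer mixture) | COC1(C)[C@@H](CO)C[C@H](CCCCCCC)O1 | intermediate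
6 | (3S,5S)‑5‑heptyl‑3‑(iodomethyl)‑2‑methoxy‑2‑methyloxolane | COC1(C)[C@@H](CI)C[C@H](CCCCCCC)O1 | intermediate
7 | ethyl 2‑[(dimethylamino)methylidene]‑3‑oxobutanoate | CCOC(=O)C(=CN(C)C)C(C)=O | starting material
8 | (E)‑but‑2‑enoyl chloride | C/C=C/C(Cl)=O | starting material
9 | ethyl (6E)‑2‑[(dimethylamino)methylidene]‑3,5‑dioxooct‑6‑enoate | CCOC(=O)C(=CN(C)C)C(=O)CC(=O)/C=C/C | intermediate
10 | ethyl 4‑oxo‑6‑[(E)‑prop‑1‑enyl]‑4H‑pyran‑3‑carboxylate | CCOC(=O)C1=COC(/C=C/C)=CC1=O | intermediate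
11 | lithium enolate of ethyl 4‑oxo‑6‑[(E)‑prop‑1‑enyl]‑3,4‑dihydro‑2H‑pyran‑3‑carboxylate | CCOC(=O)C1=C([O-])C=C(/C=C/C)OC1.[Li+] | intermediate
12 | ethyl 6‑[(E)‑prop‑1‑enyl]‑4‑(trifluoromethylsulfonyloxy)‑2H‑pyran‑3‑carboxylate | CCOC(=O)C1=C(OS(=O)(=O)C(F)(F)F)C=C(/C=C/C)OC1 | intermediate
13 | 3‑(hydroxymethyl)‑6‑[(E)‑prop‑1‑enyl]‑2H‑pyran‑4‑yl trifluoromethanesulfonate | OCC1=C(OS(=O)(=O)C(F)(F)F)C=C(/C=C/C)OC1 | intermediate
14 | 3‑formyl‑6‑[(E)‑prop‑1‑enyl]‑2H‑pyran‑4‑yl trifluoromethanesulfonate | O=CC1=C(OS(=O)(=O)C(F)(F)F)C=C(/C=C/C)OC1 | intermediate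
15 | {[(3S,5S)‑5‑heptyl‑2‑methoxy‑2‑methyloxolan‑3‑yl]methyl}zinc iodide | COC1(C)[C@@H](C[Zn]I)C[C@H](CCCCCCC)O1 | intermediate
16 | 4‑{[(3S,5S)‑5‑heptyl‑2‑methoxy‑2‑methyloxolan‑3‑yl]methyl}‑6‑[(E)‑prop‑1‑enyl]‑2H‑pyran‑3‑carbaldehyde | COC1(C)[C@@H](CC2=C(C=O)COC(/C=C/C)=C2)C[C@H](CCCCCCC)O1 | intermediate
17 | 4‑[(2S,4S)‑2‑acetyl‑4‑hydroxyundecyl]‑6‑[(E)‑prop‑1‑enyl]‑2H‑pyran‑3‑carbaldehyde | CC(=O)[C@@H](CC1=C(C=O)COC(/C=C/C)=C1)C[C@@H](O)CCCCCCC | intermediate
18 | 4‑[(2S)‑2‑acetyl‑4‑oxoundecyl]‑6‑[(E)‑prop‑1‑enyl]‑2H‑pyran‑3‑carbaldehyde | CC(=O)[C@@H](CC1=C(C=O)COC(/C=C/C)=C1)CC(=O)CCCCCCC | intermediate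
19 | (6S,7S)‑7‑hydroxy‑7‑methyl‑6‑(2‑oxononyl)‑3‑[(E)‑prop‑1‑enyl]‑6,7‑dihydro‑1H‑isochromen‑8(5H)‑one | C/C=C/C1=CC2=C(CO1)C(=O)[C@@](C)(O)[C@H](CC(=O)CCCCCCC)C2 | target

**Step count and risks**
Total: 10 steps. Longest linear sequence: 7 steps (steps 4–10, from 7 and 8).

Step 10. Three processes could spoil the ring closure. The donor‑conjugated formyl group may form the enaminol only slowly. The carbene may be consumed by conjugate addition to the ring‑opened dienone valence isomer of the 2H‑pyran. Facial discrimination at the acetyl carbonyl may be too weak, or the amine may slowly epimerise C6. The fallback sets out from 18 and uses single‑electron polarity reversal instead. SmI2 (2.2 equiv, THF, −78 °C) should reduce the formyl group to a samarium ketyl that adds to the acetyl group through a chelated chair, giving the cis‑diol 1‑[(6S,7S,8R)‑7,8‑dihydroxy‑7‑methyl‑3‑[(E)‑prop‑1‑enyl]‑5,6,7,8‑tetrahydro‑1H‑isochromen‑6‑yl]nonan‑2‑one F1. MnO2 in CH2Cl2 then oxidises only the secondary allylic carbinol at C8, and the route is rejoined at 19.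

Step 6. The alcohol 13 has no acceptor on the pyran, so electrocyclic opening to a cross‑conjugated dienone and subsequent oligomerisation may outrun the oxidation; hydride addition–elimination at the triflate‑bearing carbon is a second possible loss. The fallback never passes through the alcohol oxidation level. It sets out from 8 and purchased N‑methoxy‑N‑methyl‑3‑oxobutanamide. Condensation of the amide with N,N‑dimethylformamide dimethyl acetal gives 2‑[(dimethylamino)methylidene]‑N‑methoxy‑N‑methyl‑3‑oxobutanamide F2. Its lithium enolate (LiN(SiMe3)2) is acylated with 8 to (6E)‑2‑[(dimethylamino)methylidene]‑N‑methoxy‑N‑methyl‑3,5‑dioxooct‑6‑enamide F3 (not isolated), which aqueous HCl cyclises to N‑methoxy‑N‑methyl‑4‑oxo‑6‑[(E)‑prop‑1‑enyl]‑4H‑pyran‑3‑carboxamide F4. LiBH(s‑Bu)3 followed by the pyridyl triflimide gives, through the lithium enolate of N‑methoxy‑N‑methyl‑4‑oxo‑6‑[(E)‑prop‑1‑enyl]‑3,4‑dihydro‑2H‑pyran‑3‑carboxamide F5 (not isolated), the triflate 3‑[methoxy(methyl)carbamoyl]‑6‑[(E)‑prop‑1‑enyl]‑2H‑pyran‑4‑yl trifluoromethanesulfonate F6. i‑Bu2AlH at −78 °C reduces the N‑methoxy‑N‑methylamide through its chelated aluminium hemiaminal directly to the aldehyde, and the route is rejoined at 14.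

Step 2. MeLi may enolise the α‑branched lactone and erode the configuration of the future C6, the lithium alkoxide may lose formaldehyde by retro‑aldol cleavage, and the free β‑hydroxy ketone 4 may dehydrate during ketalisation. The fallback sets out from 3 and transfers the acyl group through an N‑methoxy‑N‑methylamide instead. Silylation (t‑BuMe2SiCl, imidazole) gives (3R,5S)‑3‑{[tert‑butyl(dimethyl)silyl]oxymethyl}‑5‑heptyloxolan‑2‑one F7. Aminolysis with MeNH(OMe)·HCl and Me3Al opens the lactone to (2R,4S)‑2‑{[tert‑butyl(dimethyl)silyl]oxymethyl}‑4‑hydroxy‑N‑methoxy‑N‑methylundecanamide F8. MeMgBr (excess, THF, 0 °C) stops at the ketone (3R,5S)‑3‑{[tert‑butyl(dimethyl)silyl]oxymethyl}‑5‑hydroxydodecan‑2‑one F9. Camphorsulfonic acid in methanol then closes the cyclic methyl ketal and removes the primary silyl ether, and the route is rejoined at 5.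

**Further compounds**
F1 | step 10 | 1‑[(6S,7S,8R)‑7,8‑dihydroxy‑7‑methyl‑3‑[(E)‑prop‑1‑enyl]‑5,6,7,8‑tetrahydro‑1H‑isochromen‑6‑yl]nonan‑2‑one | C/C=C/C1=CC2=C(CO1)[C@@H](O)[C@@](C)(O)[C@H](CC(=O)CCCCCCC)C2
F2 | step 6 | 2‑[(dimethylamino)methylidene]‑N‑methoxy‑N‑methyl‑3‑oxobutanamide | CON(C)C(=O)C(=CN(C)C)C(C)=O
F3 | step 6 | (6E)‑2‑[(dimethylamino)methylidene]‑N‑methoxy‑N‑methyl‑3,5‑dioxooct‑6‑enamide | CON(C)C(=O)C(=CN(C)C)C(=O)CC(=O)/C=C/C
F4 | step 6 | N‑methoxy‑N‑methyl‑4‑oxo‑6‑[(E)‑prop‑1‑enyl]‑4H‑pyran‑3‑carboxamide | CON(C)C(=O)C1=COC(/C=C/C)=CC1=O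
F5 | step 6 | lithium enolate of N‑methoxy‑N‑methyl‑4‑oxo‑6‑[(E)‑prop‑1‑enyl]‑3,4‑dihydro‑2H‑pyran‑3‑carboxamide | CON(C)C(=O)C1=C([O-])C=C(/C=C/C)OC1.[Li+]
F6 | step 6 | 3‑[methoxy(methyl)carbamoyl]‑6‑[(E)‑prop‑1‑enyl]‑2H‑pyran‑4‑yl trifluoromethanesulfonate | CON(C)C(=O)C1=C(OS(=O)(=O)C(F)(F)F)C=C(/C=C/C)OC1
F7 | step 2 | (3R,5S)‑3‑{[tert‑butyl(dimethyl)silyl]oxymethyl}‑5‑heptyloxolan‑2‑one | O=C1[C@@H](CO[Si](C)(C)C(C)(C)C)C[C@H](CCCCCCC)O1
F8 | step 2 | (2R,4S)‑2‑{[tert‑butyl(dimethyl)silyl]oxymethyl}‑4‑hydroxy‑N‑methoxy‑N‑methylundecanamide | CON(C)C(=O)[C@@H](CO[Si](C)(C)C(C)(C)C)C[C@@H](O)CCCCCCC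
F9 | step 2 | (3R,5S)‑3‑{[tert‑butyl(dimethyl)silyl]oxymethyl}‑5‑hydroxydodecan‑2‑one | CC(=O)[C@@H](CO[Si](C)(C)C(C)(C)C)C[C@@H](O)CCCCCCC
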